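**Retrosynthetic overview**

1. Each (2R,3S)-dihydrobenzofuran is cut at C3–C3a and O1–C7a: a formal (3+2) union of an (R)-β-hydroxy ester (O1–C2–C3 plus the C2 aryl group) with an arene that offers C3a and C7a as neighbouring electrophilic carbons.
2. Enabling feature: in ring B (and again in ring D) C7a lies between C7 (OMe) and C3a and is para to C5, the carbon that carries the next unit. A nitro group on C7a activates a fluoride on C3a for the C–C bond and is then itself displaced by the C2 alkoxide, helped by a cyano group on C5. One arene, 3-fluoro-5-methoxy-4-nitrobenzonitrile, serves both rings.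
3. Ring order: the furan ring of the outer unit (on ring B) first; its C5 nitrile becomes the next (R)-β-hydroxy ester (Blaise reaction, asymmetric transfer hydrogenation); then the furan ring of the inner unit (on ring D) by the same annulation.
4. End game: C3' ester and C5' nitrile reduced together, Wittig olefination, enoate reduction, desilylation.

Key step: step 5

Remark: 3,5-difluoro-4-nitrobenzonitrile (7) is assumed to be a catalogue compound; TIPS = triisopropylsilyl, ArA = 3-methoxy-4-(triisopropylsilyloxy)phenyl (ring A), primed locants belong to the inner dihydrobenzofuran.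

**Route**

Step 1
Reactants: 1 4-hydroxy-3-methoxybenzonitrile
Product: 2 3-methoxy-4-(triisopropylsilyloxy)benzonitrile
Conditions: TIPSCl, imidazole, DMF, rt
Reagents that add atoms: triisopropylsilyl chloride, CC(C)[Si](Cl)(C(C)C)C(C)C
Why: Phenol silylation; the bulky silyl ether should withstand organozinc, amide bases and hydrides and is cleaved by fluoride at the end.

Step 2
Reactants: 2 3-methoxy-4-(triisopropylsilyloxy)benzonitrile and 3 ethyl bromoacetate
Product: 5 ethyl 3-ArA-3-oxopropanoate, via enamino ester 4 (not isolated)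
Conditions: Zn dust (3 equiv, activated with MeSO3H), slow addition of 3, THF, reflux; then 1 M HCl, THF, rt
Reagents that add atoms: water, O
Why: Blaise reaction: BrZnCH2CO2Et formed from 3 adds to the nitrile carbon, and mild acid hydrolysis of enamino ester 4 should give the β-keto ester without loss of the aryl silyl ether.

Step 3
Reactants: 5 ethyl 3-ArA-3-oxopropanoate
Product: 6 ethyl (3R)-3-hydroxy-3-ArA-propanoate
Conditions: RuCl(p-cymene)[(R,R)-TsDPEN] (1 mol%), HCO2H/Et3N (5:2), 30 °C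
Reagents that add atoms: none
Why: Noyori–Ikariya asymmetric transfer hydrogenation of an aryl ketone; the (R,R) ligand should deliver hydride to the face that gives the (R)-carbinol (aryl group held by a CH/π contact with the η6-arene), and the ester is not reduced.

Step 4
Reactants: 7 3,5-difluoro-4-nitrobenzonitrile
Product: 8 3-fluoro-5-methoxy-4-nitrobenzonitrile
Conditions: NaOMe (1.0 equiv), MeOH/THF, −40 → 0 °C
Reagents that add atoms: sodium methoxide, [Na+].[O-]C
Why: SNAr of a fluoride ortho to the nitro group; the methoxy group introduced deactivates the ring toward a second substitution.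

Step 5
Reactants: 6 ethyl (3R)-3-hydroxy-3-ArA-propanoate and 8 3-fluoro-5-methoxy-4-nitrobenzonitrile
Product: 11 ethyl (2R,3R)-5-cyano-7-methoxy-2-ArA-2,3-dihydro-1-benzofuran-3-carboxylate (trans), via dilithium alkoxide enolate 9 (not isolated), via C-arylated dilithium alkoxide enolate 10 (not isolated)
Conditions: LiN(iPr)2 (2.1 equiv), THF, −78 → −30 °C; LiN(SiMe3)2 (1.2 equiv), then 8, −78 → 0 °C; DMPU, 0 °C → rt; AcOH, −78 °C; then DBU (0.2 equiv), THF, rt
Reagents that add atoms: none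
Why: Proposed new method: dianion 9 (Fráter–Seebach type; closest known reactions are its C-alkylation and the SNAr α-arylation of ester enolates by 2-fluoronitroarenes) should attack C3a of 8 through its enolate carbon, because fluoride ortho to the nitro group is the most activated leaving group and the lithium-bound alkoxide is the poorer nucleophile; the more acidic arylated ester is deprotonated at once to dianion 10, which cannot undergo retro-aldol cleavage or dehydration. In 10 the alkoxide oxygen then adds to C7a and nitrite leaves (addition–elimination, 5-exo-trig attack on the ring carbon; closest known reaction is the intramolecular displacement of activated nitro groups by alkoxides), the nitro group being twisted out of the ring plane by its two ortho neighbours and the charge being taken up by the para cyano group. The step needs carbon attack at C–F before C–NO2 and alkoxide attack before enolate-oxygen attack at C7a; the first is secured by the ortho-nitro activation of the fluoride, the second by the higher basicity of the alkoxide and its sp3 tether, which reaches the ring carbon from above the ring plane. C2 is carried over unchanged from 6 because none of its bonds is broken. C3 is set under thermodynamic control: DBU equilibrates the ester α-proton to the isomer with the ester trans to the C2 aryl group, and ring opening by β-elimination is stereoelectronically blocked because the C2–O1 bond lies in the nodal plane of the enolate (the reverse would be a 5-endo-trig closure).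

Step 6
Reactants: 11 ethyl (2R,3R)-5-cyano-7-methoxy-2-ArA-2,3-dihydro-1-benzofuran-3-carboxylate
Product: 12 (2R,3S)-3-(hydroxymethyl)-7-methoxy-2-ArA-2,3-dihydro-1-benzofuran-5-carbonitrile
Conditions: LiBH4 (2 equiv), MeOH (2 equiv), THF, 0 °C → rt
Reagents that add atoms: none
Why: Chemoselective borohydride reduction of the ester in the presence of the nitrile and silyl ether; C3 is already the favoured trans epimer and its descriptor changes to S by priority only.

Step 7
Reactants: 12 (2R,3S)-3-(hydroxymethyl)-7-methoxy-2-ArA-2,3-dihydro-1-benzofuran-5-carbonitrile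
Product: 13 (2R,3S)-7-methoxy-2-ArA-3-[(triisopropylsilyloxy)methyl]-2,3-dihydro-1-benzofuran-5-carbonitrile
Conditions: TIPSCl, imidazole, DMF, rt
Reagents that add atoms: triisopropylsilyl chloride, CC(C)[Si](Cl)(C(C)C)C(C)C
Why: Silylation of the primary alcohol so that only one hydroxyl is present in the dianion chemistry of step 10.

Step 8
Reactants: 13 (2R,3S)-7-methoxy-2-ArA-3-[(triisopropylsilyloxy)methyl]-2,3-dihydro-1-benzofuran-5-carbonitrile and 3 ethyl bromoacetate
Product: 15 ethyl 3-{(2R,3S)-7-methoxy-2-ArA-3-[(triisopropylsilyloxy)methyl]-2,3-dihydro-1-benzofuran-5-yl}-3-oxopropanoate, via enamino ester 14 (not isolated)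
Conditions: Zn dust (3 equiv, activated with MeSO3H), slow addition of 3, THF, reflux; then 1 M HCl, THF, rt
Reagents that add atoms: water, O
Why: Blaise reaction as in step 2; the organozinc reagent and the brief dilute acid should leave the silyl ethers and the benzylic aryl ether intact.

Step 9
Reactants: 15 ethyl 3-{(2R,3S)-7-methoxy-2-ArA-3-[(triisopropylsilyloxy)methyl]-2,3-dihydro-1-benzofuran-5-yl}-3-oxopropanoate
Product: 16 ethyl (3R)-3-hydroxy-3-{(2R,3S)-7-methoxy-2-ArA-3-[(triisopropylsilyloxy)methyl]-2,3-dihydro-1-benzofuran-5-yl}propanoate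
Conditions: RuCl(p-cymene)[(R,R)-TsDPEN] (2 mol%), HCO2H/Et3N (5:2), 30 °C
Reagents that add atoms: none
Why: Noyori–Ikariya asymmetric transfer hydrogenation as in step 3; the new carbinol centre is set by the catalyst, the existing stereocentres being remote.

Step 10
Reactants: 16 ethyl (3R)-3-hydroxy-3-{(2R,3S)-7-methoxy-2-ArA-3-[(triisopropylsilyloxy)methyl]-2,3-dihydro-1-benzofuran-5-yl}propanoate and 8 3-fluoro-5-methoxy-4-nitrobenzonitrile
Product: 19 ethyl (2R,3R)-5-cyano-7-methoxy-2-{(2R,3S)-7-methoxy-2-ArA-3-[(triisopropylsilyloxy)methyl]-2,3-dihydro-1-benzofuran-5-yl}-2,3-dihydro-1-benzofuran-3-carboxylate, via dilithium alkoxide enolate 17 (not isolated), via C-arylated dilithium alkoxide enolate 18 (not isolated)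
Conditions: LiN(iPr)2 (2.1 equiv), THF, −78 → −30 °C; LiN(SiMe3)2 (1.2 equiv), then 8, −78 → 0 °C; DMPU, 0 °C → rt; AcOH, −78 °C; then DBU (0.2 equiv), THF, rt
Reagents that add atoms: none
Why: Proposed new method: the same dianion annulation as in step 5 (closest known reactions: C-alkylation of β-hydroxy ester dianions, SNAr α-arylation of ester enolates by 2-fluoronitroarenes, intramolecular displacement of activated nitro groups by alkoxides), in which the enolate carbon of 17 displaces fluoride at C3a', the alkoxide of 18 displaces the nitro group at C7a' para to the nitrile, C2' is carried over from 16 and C3' is equilibrated to trans by DBU.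

Step 11
Reactants: 19 ethyl (2R,3R)-5-cyano-7-methoxy-2-{(2R,3S)-7-methoxy-2-ArA-3-[(triisopropylsilyloxy)methyl]-2,3-dihydro-1-benzofuran-5-yl}-2,3-dihydro-1-benzofuran-3-carboxylate
Product: 21 (2R,3S)-3-(hydroxymethyl)-7-methoxy-2-{(2R,3S)-7-methoxy-2-ArA-3-[(triisopropylsilyloxy)methyl]-2,3-dihydro-1-benzofuran-5-yl}-2,3-dihydro-1-benzofuran-5-carbaldehyde, via hydroxy aldimine 20 (not isolated)
Conditions: iBu2AlH (5 equiv), CH2Cl2, −78 → −30 °C; aqueous potassium sodium tartrate, then dilute citric acid, rt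
Reagents that add atoms: water, O
Why: iBu2AlH should reduce the ester to the primary alcohol and the nitrile only to the imine stage, which hydrolyses through aldimine 20 to the aldehyde on work-up; no stereocentre is touched.

Step 12
Reactants: 21 (2R,3S)-3-(hydroxymethyl)-7-methoxy-2-{(2R,3S)-7-methoxy-2-ArA-3-[(triisopropylsilyloxy)methyl]-2,3-dihydro-1-benzofuran-5-yl}-2,3-dihydro-1-benzofuran-5-carbaldehyde and 22 ethyl (triphenylphosphoranylidene)acetate
Product: 23 ethyl (2E)-3-[(2R,3S)-3-(hydroxymethyl)-7-methoxy-2-{(2R,3S)-7-methoxy-2-ArA-3-[(triisopropylsilyloxy)methyl]-2,3-dihydro-1-benzofuran-5-yl}-2,3-dihydro-1-benzofuran-5-yl]prop-2-enoate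
Conditions: 22 (1.5 equiv), toluene, 80 °C
Reagents that add atoms: none
Why: Wittig olefination with a stabilised ylide should give the (E)-enoate and tolerates the free hydroxyl.

Step 13
Reactants: 23 ethyl (2E)-3-[(2R,3S)-3-(hydroxymethyl)-7-methoxy-2-{(2R,3S)-7-methoxy-2-ArA-3-[(triisopropylsilyloxy)methyl]-2,3-dihydro-1-benzofuran-5-yl}-2,3-dihydro-1-benzofuran-5-yl]prop-2-enoate
Product: 24 (2E)-3-[(2R,3S)-3-(hydroxymethyl)-7-methoxy-2-{(2R,3S)-7-methoxy-2-ArA-3-[(triisopropylsilyloxy)methyl]-2,3-dihydro-1-benzofuran-5-yl}-2,3-dihydro-1-benzofuran-5-yl]prop-2-en-1-ol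
Conditions: iBu2AlH (4 equiv), CH2Cl2, −78 °C; aqueous potassium sodium tartrate
Reagents that add atoms: none
Why: 1,2-Reduction of the enoate to the allylic alcohol with retention of the (E)-alkene.

Step 14
Reactants: 24 (2E)-3-[(2R,3S)-3-(hydroxymethyl)-7-methoxy-2-{(2R,3S)-7-methoxy-2-ArA-3-[(triisopropylsilyloxy)methyl]-2,3-dihydro-1-benzofuran-5-yl}-2,3-dihydro-1-benzofuran-5-yl]prop-2-en-1-ol
Product: 25 CNP0250921.1
Conditions: Bu4NF (3 equiv), AcOH (3 equiv), THF, 0 °C → rt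
Reagents that add atoms: none
Why: Fluoride cleaves the aryl and the primary silyl ether; the acetic acid buffer should prevent phenoxide-driven opening of the benzylic aryl ether.

**Compound list**

1 | 4-hydroxy-3-methoxybenzonitrile | COc1cc(C#N)ccc1O | starting material
2 | 3-methoxy-4-(triisopropylsilyloxy)benzonitrile | COc1cc(C#N)ccc1O[Si](C(C)C)(C(C)C)C(C)C | intermediate
3 | ethyl bromoacetate | CCOC(=O)CBr | starting material
4 | ethyl (Z)-3-amino-3-ArA-prop-2-enoate | CCOC(=O)/C=C(\N)c1ccc(O[Si](C(C)C)(C(C)C)C(C)C)c(OC)c1 | intermediate (not isolated)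
5 | ethyl 3-ArA-3-oxopropanoate | CCOC(=O)CC(=O)c1ccc(O[Si](C(C)C)(C(C)C)C(C)C)c(OC)c1 | intermediate
6 | ethyl (3R)-3-hydroxy-3-ArA-propanoate | CCOC(=O)C[C@@H](O)c1ccc(O[Si](C(C)C)(C(C)C)C(C)C)c(OC)c1 | intermediate
7 | 3,5-difluoro-4-nitrobenzonitrile | N#Cc1cc(F)c([N+](=O)[O-])c(F)c1 | starting material
8 | 3-fluoro-5-methoxy-4-nitrobenzonitrile | COc1cc(C#N)cc(F)c1[N+](=O)[O-] | intermediate
9 | dilithium alkoxide (E)-enolate of 6 | [Li+].[Li+].CCO/C([O-])=C/[C@@H]([O-])c1ccc(O[Si](C(C)C)(C(C)C)C(C)C)c(OC)c1 | intermediate (not isolated)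
10 | dilithium alkoxide enolate of ethyl (3R)-2-(5-cyano-3-methoxy-2-nitrophenyl)-3-hydroxy-3-ArA-propanoate | [Li+].[Li+].CCO/C([O-])=C(\c1cc(C#N)cc(OC)c1[N+](=O)[O-])[C@@H]([O-])c1ccc(O[Si](C(C)C)(C(C)C)C(C)C)c(OC)c1 | intermediate (not isolated)
11 | ethyl (2R,3R)-5-cyano-7-methoxy-2-ArA-2,3-dihydro-1-benzofuran-3-carboxylate | COc1cc([C@@H]2Oc3c(OC)cc(C#N)cc3[C@H]2C(=O)OCC)ccc1O[Si](C(C)C)(C(C)C)C(C)C | intermediate
12 | (2R,3S)-3-(hydroxymethyl)-7-methoxy-2-ArA-2,3-dihydro-1-benzofuran-5-carbonitrile | COc1cc([C@@H]2Oc3c(OC)cc(C#N)cc3[C@H]2CO)ccc1O[Si](C(C)C)(C(C)C)C(C)C | intermediate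
13 | (2R,3S)-7-methoxy-2-ArA-3-[(triisopropylsilyloxy)methyl]-2,3-dihydro-1-benzofuran-5-carbonitrile | COc1cc([C@@H]2Oc3c(OC)cc(C#N)cc3[C@H]2CO[Si](C(C)C)(C(C)C)C(C)C)ccc1O[Si](C(C)C)(C(C)C)C(C)C | intermediate
14 | ethyl (Z)-3-amino-3-(dihydrobenzofuran-5-yl)prop-2-enoate derived from 13 | COc1cc([C@@H]2Oc3c(OC)cc(/C(N)=C/C(=O)OCC)cc3[C@H]2CO[Si](C(C)C)(C(C)C)C(C)C)ccc1O[Si](C(C)C)(C(C)C)C(C)C | intermediate (not isolated)
15 | ethyl 3-{(2R,3S)-7-methoxy-2-ArA-3-[(triisopropylsilyloxy)methyl]-2,3-dihydro-1-benzofuran-5-yl}-3-oxopropanoate | COc1cc([C@@H]2Oc3c(OC)cc(C(=O)CC(=O)OCC)cc3[C@H]2CO[Si](C(C)C)(C(C)C)C(C)C)ccc1O[Si](C(C)C)(C(C)C)C(C)C | intermediate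
16 | ethyl (3R)-3-hydroxy-3-{(2R,3S)-7-methoxy-2-ArA-3-[(triisopropylsilyloxy)methyl]-2,3-dihydro-1-benzofuran-5-yl}propanoate | COc1cc([C@@H]2Oc3c(OC)cc([C@H](O)CC(=O)OCC)cc3[C@H]2CO[Si](C(C)C)(C(C)C)C(C)C)ccc1O[Si](C(C)C)(C(C)C)C(C)C | intermediate
17 | dilithium alkoxide (E)-enolate of 16 | [Li+].[Li+].COc1cc([C@@H]2Oc3c(OC)cc([C@H]([O-])/C=C(\[O-])OCC)cc3[C@H]2CO[Si](C(C)C)(C(C)C)C(C)C)ccc1O[Si](C(C)C)(C(C)C)C(C)C | intermediate (not isolated)
18 | dilithium alkoxide enolate of the 2-(5-cyano-3-methoxy-2-nitrophenyl) derivative of 16 | [Li+].[Li+].COc1cc([C@@H]2Oc3c(OC)cc([C@H]([O-])/C(c4cc(C#N)cc(OC)c4[N+](=O)[O-])=C(\[O-])OCC)cc3[C@H]2CO[Si](C(C)C)(C(C)C)C(C)C)ccc1O[Si](C(C)C)(C(C)C)C(C)C | intermediate (not isolated)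
19 | ethyl (2R,3R)-5-cyano-7-methoxy-2-{(2R,3S)-7-methoxy-2-ArA-3-[(triisopropylsilyloxy)methyl]-2,3-dihydro-1-benzofuran-5-yl}-2,3-dihydro-1-benzofuran-3-carboxylate | COc1cc([C@@H]2Oc3c(OC)cc([C@@H]4Oc5c(OC)cc(C#N)cc5[C@H]4C(=O)OCC)cc3[C@H]2CO[Si](C(C)C)(C(C)C)C(C)C)ccc1O[Si](C(C)C)(C(C)C)C(C)C | intermediate
20 | aldimine of 21 (C5'–CH=NH, C3'–CH2OH) | COc1cc([C@@H]2Oc3c(OC)cc([C@@H]4Oc5c(OC)cc(C=N)cc5[C@H]4CO)cc3[C@H]2CO[Si](C(C)C)(C(C)C)C(C)C)ccc1O[Si](C(C)C)(C(C)C)C(C)C | intermediate (not isolated)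
21 | (2R,3S)-3-(hydroxymethyl)-7-methoxy-2-{(2R,3S)-7-methoxy-2-ArA-3-[(triisopropylsilyloxy)methyl]-2,3-dihydro-1-benzofuran-5-yl}-2,3-dihydro-1-benzofuran-5-carbaldehyde | COc1cc([C@@H]2Oc3c(OC)cc([C@@H]4Oc5c(OC)cc(C=O)cc5[C@H]4CO)cc3[C@H]2CO[Si](C(C)C)(C(C)C)C(C)C)ccc1O[Si](C(C)C)(C(C)C)C(C)C | intermediate
22 | ethyl (triphenylphosphoranylidene)acetate | CCOC(=O)C=P(c1ccccc1)(c1ccccc1)c1ccccc1 | starting material
23 | ethyl (2E)-3-aryl-prop-2-enoate from 21 (bis-silyl ether, free C3'–CH2OH) | COc1cc([C@@H]2Oc3c(OC)cc([C@@H]4Oc5c(OC)cc(/C=C/C(=O)OCC)cc5[C@H]4CO)cc3[C@H]2CO[Si](C(C)C)(C(C)C)C(C)C)ccc1O[Si](C(C)C)(C(C)C)C(C)C | intermediate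
24 | bis(triisopropylsilyl) ether of the target (phenol of ring A and C3–CH2OH silylated) | COc1cc([C@@H]2Oc3c(OC)cc([C@@H]4Oc5c(OC)cc(/C=C/CO)cc5[C@H]4CO)cc3[C@H]2CO[Si](C(C)C)(C(C)C)C(C)C)ccc1O[Si](C(C)C)(C(C)C)C(C)C | intermediate
25 | CNP0250921.1 | COc1cc([C@@H]2Oc3c(OC)cc([C@@H]4Oc5c(OC)cc(/C=C/CO)cc5[C@H]4CO)cc3[C@H]2CO)ccc1O | target

**Step count and risks**

Total steps: 14. Longest linear sequence: 13 (steps 1–3 and 5–14; step 4 is a side branch).

Step 5 (key step). What may go wrong: single-electron transfer from the dianion to the nitroarene, oxygen- instead of carbon-arylation in the first substitution, stalling after the first substitution, or retro-aldol cleavage that erodes the C2 configuration. The fallback makes the same O1–C7a bond by known reactions on an auxiliary-made precursor; it sets out from 2 and returns at 13. iBu2AlH reduction of 2 gives 3-methoxy-4-(triisopropylsilyloxy)benzaldehyde F1. Commercial 3-methoxy-4-nitrobenzonitrile undergoes vicarious nucleophilic substitution ortho to the nitro group with tert-butyl chloroacetate and KOtBu in DMF to give tert-butyl 2-(5-cyano-3-methoxy-2-nitrophenyl)acetate F2. CF3CO2H gives 2-(5-cyano-3-methoxy-2-nitrophenyl)acetic acid F3, and pivaloyl chloride, Et3N, LiCl and (R)-4-benzyloxazolidin-2-one give the N-acyl oxazolidinone F4. An Evans syn aldol reaction of F4 with F1 (Bu2BOTf, iPr2NEt, CH2Cl2, −78 → 0 °C) should give the (2R,3R)-aldol adduct F5, and LiBH4 removes the auxiliary to give the (1R,2S)-diol F6. TIPSCl and imidazole give the primary silyl ether F7. KN(SiMe3)2 in THF (−78 → 0 °C) then closes the ring by displacement of the nitro group, para to the nitrile, by the benzylic alkoxide and gives 13.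

Step 10. What may go wrong: the same processes as in step 5, plus slower dianion formation on the larger substrate. The fallback sets out from 13 and returns at 25. iBu2AlH gives the aldehyde F8. The Evans syn aldol reaction with F4 gives the (2R,3R)-adduct F9, LiBH4 gives the diol F10 and TIPSCl/imidazole the primary silyl ether F11. KN(SiMe3)2 closes the inner ring by displacement of the nitro group to give the tris-silyl nitrile F12. iBu2AlH gives the aldehyde F13, Wittig reaction with 22 the (E)-enoate F14, and iBu2AlH the tris-silyl allylic alcohol F15. Bu4NF/AcOH then gives 25.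

Step 11. What may go wrong: over-reduction of the imine stage to the benzylic amine at the temperature needed to take the ester to the alcohol, or incomplete ester reduction. The fallback separates the two reductions; it sets out from 19 and returns at 21. LiBH4/MeOH reduces only the ester and gives the hydroxy nitrile F16; iBu2AlH (2.5 equiv, toluene, −78 °C) with mild acid hydrolysis of the aldimine then gives 21.

**Further compounds**

F1 | step 5 | 3-methoxy-4-(triisopropylsilyloxy)benzaldehyde | COc1cc(C=O)ccc1O[Si](C(C)C)(C(C)C)C(C)C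
F2 | step 5 | tert-butyl 2-(5-cyano-3-methoxy-2-nitrophenyl)acetate | COc1cc(C#N)cc(CC(=O)OC(C)(C)C)c1[N+](=O)[O-]
F3 | step 5 | 2-(5-cyano-3-methoxy-2-nitrophenyl)acetic acid | COc1cc(C#N)cc(CC(=O)O)c1[N+](=O)[O-]
F4 | step 5 | (4R)-4-benzyl-3-[2-(5-cyano-3-methoxy-2-nitrophenyl)acetyl]-1,3-oxazolidin-2-one | COc1cc(C#N)cc(CC(=O)N2[C@H](Cc3ccccc3)COC2=O)c1[N+](=O)[O-]
F5 | step 5 | (4R)-4-benzyl-3-[(2R,3R)-2-(5-cyano-3-methoxy-2-nitrophenyl)-3-hydroxy-3-ArA-propanoyl]-1,3-oxazolidin-2-one | O=C(N1[C@H](Cc2ccccc2)COC1=O)[C@H](c1cc(C#N)cc(OC)c1[N+](=O)[O-])[C@@H](O)c1ccc(O[Si](C(C)C)(C(C)C)C(C)C)c(OC)c1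
F6 | step 5 | 3-[(1R,2S)-1,3-dihydroxy-1-ArA-propan-2-yl]-5-methoxy-4-nitrobenzonitrile | OC[C@H](c1cc(C#N)cc(OC)c1[N+](=O)[O-])[C@@H](O)c1ccc(O[Si](C(C)C)(C(C)C)C(C)C)c(OC)c1
F7 | step 5 | 3-[(1R,2S)-1-hydroxy-1-ArA-3-(triisopropylsilyloxy)propan-2-yl]-5-methoxy-4-nitrobenzonitrile | CC(C)[Si](C(C)C)(C(C)C)OC[C@H](c1cc(C#N)cc(OC)c1[N+](=O)[O-])[C@@H](O)c1ccc(O[Si](C(C)C)(C(C)C)C(C)C)c(OC)c1
F8 | step 10 | (2R,3S)-7-methoxy-2-ArA-3-[(triisopropylsilyloxy)methyl]-2,3-dihydro-1-benzofuran-5-carbaldehyde | COc1cc([C@@H]2Oc3c(OC)cc(C=O)cc3[C@H]2CO[Si](C(C)C)(C(C)C)C(C)C)ccc1O[Si](C(C)C)(C(C)C)C(C)C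
F9 | step 10 | (2R,3R)-syn aldol adduct of F4 with F8 (N-acyl oxazolidinone) | COc1cc([C@@H]2Oc3c(OC)cc([C@H](O)[C@H](C(=O)N4[C@H](Cc5ccccc5)COC4=O)c4cc(C#N)cc(OC)c4[N+](=O)[O-])cc3[C@H]2CO[Si](C(C)C)(C(C)C)C(C)C)ccc1O[Si](C(C)C)(C(C)C)C(C)C
F10 | step 10 | (1R,2S)-1,3-diol from F9 | COc1cc([C@@H]2Oc3c(OC)cc([C@H](O)[C@H](CO)c4cc(C#N)cc(OC)c4[N+](=O)[O-])cc3[C@H]2CO[Si](C(C)C)(C(C)C)C(C)C)ccc1O[Si](C(C)C)(C(C)C)C(C)C
F11 | step 10 | primary triisopropylsilyl ether of F10 | COc1cc([C@@H]2Oc3c(OC)cc([C@H](O)[C@H](CO[Si](C(C)C)(C(C)C)C(C)C)c4cc(C#N)cc(OC)c4[N+](=O)[O-])cc3[C@H]2CO[Si](C(C)C)(C(C)C)C(C)C)ccc1O[Si](C(C)C)(C(C)C)C(C)C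
F12 | step 10 | tris-silyl bis(dihydrobenzofuran) 5'-carbonitrile | COc1cc([C@@H]2Oc3c(OC)cc([C@@H]4Oc5c(OC)cc(C#N)cc5[C@H]4CO[Si](C(C)C)(C(C)C)C(C)C)cc3[C@H]2CO[Si](C(C)C)(C(C)C)C(C)C)ccc1O[Si](C(C)C)(C(C)C)C(C)C
F13 | step 10 | tris-silyl bis(dihydrobenzofuran) 5'-carbaldehyde | COc1cc([C@@H]2Oc3c(OC)cc([C@@H]4Oc5c(OC)cc(C=O)cc5[C@H]4CO[Si](C(C)C)(C(C)C)C(C)C)cc3[C@H]2CO[Si](C(C)C)(C(C)C)C(C)C)ccc1O[Si](C(C)C)(C(C)C)C(C)C
F14 | step 10 | tris-silyl ethyl (E)-enoate | COc1cc([C@@H]2Oc3c(OC)cc([C@@H]4Oc5c(OC)cc(/C=C/C(=O)OCC)cc5[C@H]4CO[Si](C(C)C)(C(C)C)C(C)C)cc3[C@H]2CO[Si](C(C)C)(C(C)C)C(C)C)ccc1O[Si](C(C)C)(C(C)C)C(C)C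
F15 | step 10 | tris(triisopropylsilyl) ether of the target (allylic alcohol free) | COc1cc([C@@H]2Oc3c(OC)cc([C@@H]4Oc5c(OC)cc(/C=C/CO)cc5[C@H]4CO[Si](C(C)C)(C(C)C)C(C)C)cc3[C@H]2CO[Si](C(C)C)(C(C)C)C(C)C)ccc1O[Si](C(C)C)(C(C)C)C(C)C
F16 | step 11 | (2R,3S)-3-(hydroxymethyl)-7-methoxy-2-{(2R,3S)-7-methoxy-2-ArA-3-[(triisopropylsilyloxy)methyl]-2,3-dihydro-1-benzofuran-5-yl}-2,3-dihydro-1-benzofuran-5-carbonitrile | COc1cc([C@@H]2Oc3c(OC)cc([C@@H]4Oc5c(OC)cc(C#N)cc5[C@H]4CO)cc3[C@H]2CO[Si](C(C)C)(C(C)C)C(C)C)ccc1O[Si](C(C)C)(C(C)C)C(C)C
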